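Assumption: the target has no stereocentre, so the "single enantiomer" is simply the achiral compound; racemic sp3 intermediates are aromatised or cleaved later and need no control.

**Retrosynthetic overview**
1. Target 21 ⇐ dibenzyl ether 20 (BCl3 debenzylation) ⇐ divinyl depside 18 (each vinyl cleaved to CHO) ⇐ dibromo depside 17 (double Stille vinylation).
2. 17 ⇐ acid 7 (ring A) + phenol 15 (ring B): the depside ester bond, made by TFAA esterification.
3. Ring A: 7 ⇐ 5 ⇐ dione 4 ⇐ methyl acetoacetate 1 + methyl crotonate 2 by intermolecular Michael addition (the key C–C bond) and Dieckmann closure. Br2 then aromatises the ring and places a bromine at each future formyl position.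
4. Ring B: 15 ⇐ 12 ⇐ atraric acid 8 (bought as the arene). The C5 methyl comes from Rieche formylation and ionic hydrogenation, followed by 4-OBn, 2-OMe and hydrogenolysis.
5. Ring order: ring A is the only ring built (cyclohexanedione in step 1, aromatic in step 2); ring B is purchased; the two are joined in step 10.

**Route**

Step 1
Reactants: 1 methyl acetoacetate; 2 methyl (E)-but-2-enoate
Product: 4 methyl 6-methyl-2,4-dioxocyclohexane-1-carboxylate, via Michael adduct 3 (not isolated)
Conditions: NaOMe (1.1 equiv), MeOH, reflux, 12 h; then aq. HCl, 0 °C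
Reagents that add atoms: none
Why: The acetoacetate enolate adds to the β-carbon of the crotonate (intermolecular Michael addition, the bond that joins the two fragments) and the methyl-ketone enolate of 3 closes onto the distal ester (Dieckmann/Claisen condensation), driven by the stabilised enolate of 4; the two new stereocentres are racemic and are erased in step 2.

Step 2
Reactants: 4 methyl 6-methyl-2,4-dioxocyclohexane-1-carboxylate
Product: 5 methyl 3,5-dibromo-2,4-dihydroxy-6-methylbenzoate
Conditions: Br2 (3.1 equiv), AcOH, rt, 16 h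
Reagents that add atoms: bromine, BrBr
Why: α-Bromination of the enolised β-diketone and loss of HBr aromatise the ring (oxidative aromatisation), and the resulting resorcinol is brominated at both free positions (electrophilic aromatic substitution), marking C3 and C5.

Step 3
Reactants: 5 methyl 3,5-dibromo-2,4-dihydroxy-6-methylbenzoate
Product: 6 methyl 2,4-bis(benzyloxy)-3,5-dibromo-6-methylbenzoate
Conditions: BnBr (2.5 equiv), K2CO3 (3 equiv), DMF, 70 °C, 12 h
Reagents that add atoms: benzyl bromide, BrCc1ccccc1
Why: Williamson ether synthesis; the acidic dibromophenols are fully ionised and DMF with heat overcomes the hindrance and the chelation of the 2-OH.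

Step 4
Reactants: 6 methyl 2,4-bis(benzyloxy)-3,5-dibromo-6-methylbenzoate
Product: 7 2,4-bis(benzyloxy)-3,5-dibromo-6-methylbenzoic acid
Conditions: KOH (10 equiv), DMSO/H2O 5:1, 90 °C, 6 h; then 2 M HCl, 0 °C
Reagents that add atoms: potassium hydroxide, [K+].[OH-]
Why: Saponification by poorly solvated hydroxide in aqueous DMSO hydrolyses the di-ortho-substituted ester; the aryl bromides have no ortho hydrogen (no aryne) and are not activated for SNAr.

Step 5
Reactants: 8 methyl 2,4-dihydroxy-3,6-dimethylbenzoate (atraric acid)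
Product: 10 methyl 5-formyl-2,4-dihydroxy-3,6-dimethylbenzoate, via chloro(methoxy)methyl arene 9 (not isolated)
Conditions: Cl2CHOMe (1.5 equiv), TiCl4 (2.5 equiv), CH2Cl2, 0 °C to rt, 3 h; then 1 M HCl, ice
Reagents that add atoms: dichloromethyl methyl ether, COC(Cl)Cl; water, O
Why: Rieche formylation can only occur at C5, the single free ring position, which is ortho to the 4-OH and para to the 2-OH; aqueous work-up hydrolyses 9 to the aldehyde.

Step 6
Reactants: 10 methyl 5-formyl-2,4-dihydroxy-3,6-dimethylbenzoate
Product: 12 methyl 2,4-dihydroxy-3,5,6-trimethylbenzoate, via benzylic alcohol 11 (not isolated)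
Conditions: Et3SiH (3 equiv), TFA, rt, 4 h
Reagents that add atoms: none
Why: Ionic hydrogenation; the benzylic alcohol ionises readily to a cation stabilised by the ortho and para hydroxyls (quinone methide) and takes up a second hydride to give the methyl group.

Step 7
Reactants: 12 methyl 2,4-dihydroxy-3,5,6-trimethylbenzoate
Product: 13 methyl 4-(benzyloxy)-2-hydroxy-3,5,6-trimethylbenzoate
Conditions: BnBr (1.1 equiv), K2CO3 (1.2 equiv), acetone, reflux, 12 h
Reagents that add atoms: benzyl bromide, BrCc1ccccc1
Why: Selective Williamson etherification; the 4-OH (para to the ester, not hydrogen-bonded) is ionised and alkylated, while the 2-OH is held in a hydrogen bond to the ester carbonyl.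

Step 8
Reactants: 13 methyl 4-(benzyloxy)-2-hydroxy-3,5,6-trimethylbenzoate
Product: 14 methyl 4-(benzyloxy)-2-methoxy-3,5,6-trimethylbenzoate
Conditions: MeI (5 equiv), K2CO3 (3 equiv), DMF, 60 °C, 16 h
Reagents that add atoms: iodomethane, CI
Why: Williamson O-methylation under forcing conditions (excess MeI, dipolar aprotic solvent) alkylates the remaining chelated phenol.

Step 9
Reactants: 14 methyl 4-(benzyloxy)-2-methoxy-3,5,6-trimethylbenzoate
Product: 15 methyl 4-hydroxy-2-methoxy-3,5,6-trimethylbenzoate
Conditions: H2 (1 atm), 10% Pd/C, EtOAc, rt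
Reagents that add atoms: none
Why: Catalytic hydrogenolysis cleaves the benzyl ether only, freeing the 4-OH for ester formation.

Step 10
Reactants: 7 2,4-bis(benzyloxy)-3,5-dibromo-6-methylbenzoic acid; 15 methyl 4-hydroxy-2-methoxy-3,5,6-trimethylbenzoate
Product: 17 methyl 4-{[2,4-bis(benzyloxy)-3,5-dibromo-6-methylbenzoyl]oxy}-2-methoxy-3,5,6-trimethylbenzoate, via mixed trifluoroacetic anhydride 16 (not isolated)
Conditions: TFAA (4 equiv), toluene, rt, 6 h
Reagents that add atoms: none
Why: Mixed-anhydride (TFAA) esterification; the di-ortho-substituted, alkoxy-rich aroyl trifluoroacetate ionises to a small acylium-like electrophile that acylates even a 2,6-dimethylphenol, and bromides, benzyl ethers and esters are inert.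

Step 11
Reactants: 17 methyl 4-{[2,4-bis(benzyloxy)-3,5-dibromo-6-methylbenzoyl]oxy}-2-methoxy-3,5,6-trimethylbenzoate
Product: 18 methyl 4-{[2,4-bis(benzyloxy)-3,5-diethenyl-6-methylbenzoyl]oxy}-2-methoxy-3,5,6-trimethylbenzoate
Conditions: CH2=CHSnBu3 (3 equiv), Pd(P(t-Bu)3)2 (10 mol%), CsF (4.5 equiv), 1,4-dioxane, 100 °C
Reagents that add atoms: tributyl(vinyl)stannane, C=C[Sn](CCCC)(CCCC)CCCC
Why: Stille coupling with a bulky electron-rich phosphine and fluoride activation handles di-ortho-substituted aryl bromides; the neutral, carbonate-free medium spares both esters and disfavours C–H arylation of the neighbouring benzyl groups.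

Step 12
Reactants: 18 methyl 4-{[2,4-bis(benzyloxy)-3,5-diethenyl-6-methylbenzoyl]oxy}-2-methoxy-3,5,6-trimethylbenzoate
Product: 20 methyl 4-{[2,4-bis(benzyloxy)-3,5-diformyl-6-methylbenzoyl]oxy}-2-methoxy-3,5,6-trimethylbenzoate, via tetraol 19 (not isolated)
Conditions: OsO4 (5 mol%), NMO (3 equiv), acetone/H2O 4:1, rt; then NaIO4 (4 equiv), rt
Reagents that add atoms: N-methylmorpholine N-oxide, C[N+]1([O-])CCOCC1; water, O; osmium tetroxide (catalytic oxygen carrier), O=[Os](=O)(=O)=O
Why: Upjohn dihydroxylation of the two terminal alkenes followed by periodate glycol cleavage (Lemieux–Johnson-type sequence) gives the aldehydes under near-neutral conditions; the diol stereocentres of 19 are uncontrolled and destroyed in the cleavage.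

Step 13
Reactants: 20 methyl 4-{[2,4-bis(benzyloxy)-3,5-diformyl-6-methylbenzoyl]oxy}-2-methoxy-3,5,6-trimethylbenzoate
Product: 21 methyl 4-[(3,5-diformyl-2,4-dihydroxy-6-methylbenzoyl)oxy]-2-methoxy-3,5,6-trimethylbenzoate
Conditions: BCl3 (1 M in CH2Cl2, 4 equiv), C6HMe5 (6 equiv), CH2Cl2, −78 °C, 30 min; then H2O
Reagents that add atoms: none
Why: Lewis-acid debenzylation with a cation scavenger; both benzyl ethers sit ortho to carbonyl groups and are cleaved by chelation-assisted ionisation at −78 °C, where the aldehydes, the depside ester and the ring-B methyl ether survive.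

**Compound list**
1 | methyl acetoacetate (methyl 3-oxobutanoate) | CC(=O)CC(=O)OC | starting material
2 | methyl (E)-but-2-enoate (methyl crotonate) | C/C=C/C(=O)OC | starting material
3 | dimethyl 2-acetyl-3-methylpentanedioate (Michael adduct, racemic diastereomer mixture, not isolated) | COC(=O)CC(C)C(C(C)=O)C(=O)OC | intermediate
4 | methyl 6-methyl-2,4-dioxocyclohexane-1-carboxylate (racemic, largely enolised) | COC(=O)C1C(C)CC(=O)CC1=O | intermediate
5 | methyl 3,5-dibromo-2,4-dihydroxy-6-methylbenzoate | COC(=O)c1c(C)c(Br)c(O)c(Br)c1O | intermediate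
6 | methyl 2,4-bis(benzyloxy)-3,5-dibromo-6-methylbenzoate | COC(=O)c1c(C)c(Br)c(OCc2ccccc2)c(Br)c1OCc3ccccc3 | intermediate
7 | 2,4-bis(benzyloxy)-3,5-dibromo-6-methylbenzoic acid | OC(=O)c1c(C)c(Br)c(OCc2ccccc2)c(Br)c1OCc3ccccc3 | intermediate
8 | methyl 2,4-dihydroxy-3,6-dimethylbenzoate (atraric acid) | COC(=O)c1c(C)cc(O)c(C)c1O | starting material
9 | methyl 5-[chloro(methoxy)methyl]-2,4-dihydroxy-3,6-dimethylbenzoate (racemic, not isolated) | COC(=O)c1c(C)c(C(Cl)OC)c(O)c(C)c1O | intermediate
10 | methyl 5-formyl-2,4-dihydroxy-3,6-dimethylbenzoate | COC(=O)c1c(C)c(C=O)c(O)c(C)c1O | intermediate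
11 | methyl 2,4-dihydroxy-5-(hydroxymethyl)-3,6-dimethylbenzoate (not isolated) | COC(=O)c1c(C)c(CO)c(O)c(C)c1O | intermediate
12 | methyl 2,4-dihydroxy-3,5,6-trimethylbenzoate | COC(=O)c1c(C)c(C)c(O)c(C)c1O | intermediate
13 | methyl 4-(benzyloxy)-2-hydroxy-3,5,6-trimethylbenzoate | COC(=O)c1c(C)c(C)c(OCc2ccccc2)c(C)c1O | intermediate
14 | methyl 4-(benzyloxy)-2-methoxy-3,5,6-trimethylbenzoate | COC(=O)c1c(C)c(C)c(OCc2ccccc2)c(C)c1OC | intermediate
15 | methyl 4-hydroxy-2-methoxy-3,5,6-trimethylbenzoate | COC(=O)c1c(C)c(C)c(O)c(C)c1OC | intermediate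
16 | 2,4-bis(benzyloxy)-3,5-dibromo-6-methylbenzoic trifluoroacetic anhydride (not isolated) | Cc1c(Br)c(OCc2ccccc2)c(Br)c(OCc3ccccc3)c1C(=O)OC(=O)C(F)(F)F | intermediate
17 | methyl 4-{[2,4-bis(benzyloxy)-3,5-dibromo-6-methylbenzoyl]oxy}-2-methoxy-3,5,6-trimethylbenzoate | COC(=O)c1c(C)c(C)c(OC(=O)c2c(C)c(Br)c(OCc3ccccc3)c(Br)c2OCc4ccccc4)c(C)c1OC | intermediate
18 | methyl 4-{[2,4-bis(benzyloxy)-3,5-diethenyl-6-methylbenzoyl]oxy}-2-methoxy-3,5,6-trimethylbenzoate | COC(=O)c1c(C)c(C)c(OC(=O)c2c(C)c(C=C)c(OCc3ccccc3)c(C=C)c2OCc4ccccc4)c(C)c1OC | intermediate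
19 | methyl 4-{[2,4-bis(benzyloxy)-3,5-bis(1,2-dihydroxyethyl)-6-methylbenzoyl]oxy}-2-methoxy-3,5,6-trimethylbenzoate (stereoisomer mixture, not isolated) | COC(=O)c1c(C)c(C)c(OC(=O)c2c(C)c(C(O)CO)c(OCc3ccccc3)c(C(O)CO)c2OCc4ccccc4)c(C)c1OC | intermediate
20 | methyl 4-{[2,4-bis(benzyloxy)-3,5-diformyl-6-methylbenzoyl]oxy}-2-methoxy-3,5,6-trimethylbenzoate | COC(=O)c1c(C)c(C)c(OC(=O)c2c(C)c(C=O)c(OCc3ccccc3)c(C=O)c2OCc4ccccc4)c(C)c1OC | intermediate
21 | methyl 4-[(3,5-diformyl-2,4-dihydroxy-6-methylbenzoyl)oxy]-2-methoxy-3,5,6-trimethylbenzoate | COC(=O)c1c(C)c(C)c(OC(=O)c2c(C)c(C=O)c(O)c(C=O)c2O)c(C)c1OC | target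

**Step count and risks**
Total steps: 13. Longest linear sequence: 9 steps (8 → 21 through steps 5–13); the ring-A branch from 1 and 2 is 8 steps (steps 1–4 and 10–13).

Three steps most likely to fail:

Step 11 (double Stille coupling). Both C–Br bonds are flanked by two ortho substituents, so the second coupling may stall, protodebromination may compete, or palladium may cyclise onto a neighbouring benzyl ring. The fallback gives up the cross-coupling logic and sets out from 17. Hydrogenolysis (H2, Pd/C, Et3N, EtOAc) removes both bromines and both benzyl groups to give methyl 4-[(2,4-dihydroxy-6-methylbenzoyl)oxy]-2-methoxy-3,5,6-trimethylbenzoate F3. Exhaustive Duff formylation (excess hexamethylenetetramine, TFA, 90 °C, then aqueous HCl) then formylates the only two free aromatic positions, C3 and C5 of ring A; ring B is fully substituted. Both positions are ortho or para to the hydroxyls and meta to the acyl group. This returns to the route at 21, bypassing 18–20; expect a mono/di-formyl mixture that may need resubmission.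

Step 10 (TFAA esterification). Both partners are di-ortho-substituted and the two bromines make the acylium-type intermediate less favourable. The fallback sets out from 7 and replaces acid-mediated mixed-anhydride acylation by a preformed acyl chloride and phenolate. Oxalyl chloride with catalytic DMF in CH2Cl2 gives 2,4-bis(benzyloxy)-3,5-dibromo-6-methylbenzoyl chloride F1. Phenol 15 is deprotonated with NaH in THF to sodium 3-methoxy-4-(methoxycarbonyl)-2,5,6-trimethylphenolate F2. Combining the two at 0 to 50 °C returns to the route at 17.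

Step 13 (BCl3 debenzylation). The Lewis acid could also attack the chelated ring-B methyl ether or promote condensation of the aldehydes with the scavenger. The fallback sets out from 20 and changes from Lewis-acid ionisation to reductive C–O cleavage: heterogeneous hydrogenolysis (H2, 1 atm, Pd/C, EtOAc, rt, stopped after two equivalents). The aldehydes become hydrogen-bonded to the freed hydroxyls as the ethers cleave, which slows their reduction. This returns directly at 21 (new compound: none F0).

**Further compounds**
F1 | step 10 | 2,4-bis(benzyloxy)-3,5-dibromo-6-methylbenzoyl chloride | Cc1c(Br)c(OCc2ccccc2)c(Br)c(OCc3ccccc3)c1C(Cl)=O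
F2 | step 10 | sodium 3-methoxy-4-(methoxycarbonyl)-2,5,6-trimethylphenolate | COC(=O)c1c(C)c(C)c([O-])c(C)c1OC.[Na+]
F3 | step 11 | methyl 4-[(2,4-dihydroxy-6-methylbenzoyl)oxy]-2-methoxy-3,5,6-trimethylbenzoate | COC(=O)c1c(C)c(C)c(OC(=O)c2c(C)cc(O)cc2O)c(C)c1OC
F0 | step 13 | none | none
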